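**Slow steps.** What is slow in this flask has to be counted against the time it is given, so you build it up one step at a time, with [B] the concentration of coupling partner as charged and t the time.

| flask | starting material | coupling partner | remark | time |
|---|---|---|---|---|
| blue | 0.020 M | 3.5 equiv | run made earlier |  |
| amber | 0.020 M | 4.4 equiv | run made earlier |  |
| red | 0.020 M | 5 equiv | run made earlier |  |
| west | 0.020 M | 3.00 equiv |  | 2.5 d |
| south-east | 0.020 M | 6.00 equiv |  | 2.5 d |

| run | time / h | single product / % | bis adduct / % | side product / % | starting material / % | triple product / % |
|---|---|---|---|---|---|---|
| blue | 4.00 | 36 | 2 | 5 | 57 | 2 |
| blue | 10.0 | 61 | 0 | 16 | 23 | 0 |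
| blue | 20.0 | 67 | 3 | 26 | 7 | 0 |
| blue | 30.0 | 65 | 2 | 26 | 4 | 1 |
| amber | 4.00 | 46 | 1 | 6 | 49 | 0 |
| amber | 10.0 | 67 | 2 | 17 | 16 | 2 |
| amber | 20.0 | 71 | 2 | 19 | 3 | 1 |
| amber | 30.0 | 73 | 4 | 20 | 0 | 2 |
| red | 2.50 | 39 | 1 | 2 | 57 | 1 |
| red | 6.00 | 60 | 1 | 12 | 28 | 2 |
| red | 12.0 | 74 | 1 | 14 | 8 | 0 |
| red | 30.0 | 73 | 7 | 18 | 0 | 3 |

(readings scatter by 1.5 percentage points)

- a species is counted by the starting material in it: one side product counts as two
- the earlier runs were read with a standard deviation of 1.5 percentage points
- a reading or a percentage of triple product counts all its forms, free or not
- a reading of starting material is of its free form alone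

- which of these there is most of at the end, counted by the starting material in it, west (bis adduct / side product / triple product / single product)
- which of these there is most of at the end, counted by the starting material in it, south-east (bis adduct / side product / triple product / single product)
- amount of the one of these that there is most of at the end, in percent of the starting material charged, west
- amount of the one of these that there is most of at the end, in percent of the starting material charged, south-east

**Main step.** Red fell to 57% starting material in 2.50 h. Read as pseudo-first-order decay with the partner in excess, that gives a constant of 2.25 L mol⁻¹ h⁻¹. In west the half-life of starting material is then 5.14 h, and the time holds 11.7 of them. With this step by itself, the charge ends as single product.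

**Side path.** Now add the side product. In blue it reads 26% and then 26%, while starting material falls from 7% to 4%. Its last reading times the equivalents gives 0.910 in blue, 0.880 in amber and 0.900 in red. I therefore take it as inversely proportional to the equivalents: 30.0% in west and 15.0% in south-east.

**Over-reaction.** The rest is single product, which the partner slowly carries on to bis adduct and triple product. Count its lifetimes, N = κ[B]t, where κ is the over-reaction constant, the natural logarithm of (single + bis + triple)/single divided by [B]t. Red's last readings give κ = 0.0428 L mol⁻¹ h⁻¹, a reading resting on two small numbers, each with a scatter of 1.5 percentage points. So N is 0.154 in west and 0.308 in south-east, both under one lifetime.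

**My reckoning.** Single product is the remainder times exp(−N): 60.0% in west, more than the side product, and 62.5% in south-east, more than the side product and more than the 22.5% I reckon for bis adduct and triple product together.

**The result.** The forecast, close to mine, names single product at 61% for west and single product at 62% for south-east, adding “the later chemistry is poorly determined”. The flasks give single product at 62.6% in west and single product at 64.8% in south-east, each above my figure. The idle adduct and the back reaction of triple product make no difference to single product in either flask.

    starting material + coupling partner → single product (k = 2.10 L mol⁻¹ h⁻¹)
    coupling partner + single product → bis adduct (k = 0.0440 L mol⁻¹ h⁻¹)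
    coupling partner + bis adduct ⇌ triple product (K = 7.10 L mol⁻¹, k = 1.50 L mol⁻¹ h⁻¹)
    starting material + triple product ⇌ idle adduct, settled at all times (K = 41.0 L mol⁻¹)
    starting material + single product → side product (k = 2.50 L mol⁻¹ h⁻¹)

**More partner.** Take south-east with 24.0 equiv of coupling partner and the same time. The same reckoning gives 3.75% side product and N = 1.23, now above one lifetime, so single product comes to 28.1%. That neighbour gives 29.9% single product and 4.69% side product, and its largest share is triple product, at 49.0%.

The data were computed from invented constants, and the scatter is random.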